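The earlier runs and the new flask are calculated for an exercise; scatter was added.

Each target made costs one starting material and one partner, so their difference is an invariant: 120 mM throughout the birch run. The maple run is charged with the same 120 mM (a same-excess pair), so birch, after using 0.300 M, holds maple's charge plus target. What this invariant does not carry over is the clock, and the clock is what you need to watch here.

| setting | birch | maple | larch | alder | cedar |
|---|---|---|---|---|---|
| starting material | 0.600 M | 0.300 M | 0.600 M | 0.300 M | 0.130 M |
| partner | 0.480 M | 0.180 M | 0.960 M | 0.480 M | 0.480 M |
| catalyst | 0.0480 M | 0.0480 M | 0.0480 M | 0.0480 M | 0.0480 M |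
| time |  |  |  |  | 23 h |

| run | time / h | [target] / M |
|---|---|---|
| birch run | 0.92 | 0.0038 |
| birch run | 1.5 | 0.0093 |
| birch run | 2.3 | 0.0164 |
| birch run | 3.7 | 0.0389 |
| birch run | 5.8 | 0.0757 |
| birch run | 9.2 | 0.1361 |
| birch run | 15 | 0.2144 |
| birch run | 23 | 0.2834 |
| maple run | 0.92 | 0.0016 |
| maple run | 1.5 | 0.0048 |
| maple run | 2.3 | 0.0035 |
| maple run | 3.7 | 0.0110 |
| maple run | 5.8 | 0.0243 |
| maple run | 9.2 | 0.0322 |
| maple run | 15 | 0.0620 |
| maple run | 23 | 0.0861 |
| larch run | 0.92 | 0.0063 |
| larch run | 1.5 | 0.0151 |
| larch run | 2.3 | 0.0347 |
| larch run | 3.7 | 0.0824 |
| larch run | 5.8 | 0.1444 |
| larch run | 9.2 | 0.2489 |
| larch run | 15 | 0.3763 |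
| larch run | 23 | 0.4776 |
| alder run | 0.92 | 0.0018 |
| alder run | 1.5 | 0.0037 |
| alder run | 2.3 | 0.0095 |
| alder run | 3.7 | 0.0270 |
| alder run | 5.8 | 0.0504 |
| alder run | 9.2 | 0.0929 |
| alder run | 15 | 0.1418 |
| alder run | 23 | 0.1891 |

(each reading ± 0.002 M)

- Overall: starting material + partner -> target, with catalyst as catalyst.
- Constant volume, constant temperature.
- Bound and free are read together.
- An order is taken over about fifteen percent of the charge, up and down.

- reaction order in [starting material] at the outset, round the charge of the birch run, defined at two percent of the starting material turned into target (one fixed amount of target, the same in the runs compared)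
- reaction order in [partner] at the outset, round the charge of the birch run, defined at two percent of the starting material turned into target
- the maple run starts with 0.300 M less of starting material and of partner than the birch run, and with no target. Compared where both hold the same amount of starting material, once fifteen percent of what the maple run was charged with has turned into target, is the maple run faster, slower or alike (within a tenth)?
- target in the cedar run at 23 h, as a share of the starting material charged
- which of these the readings show (the product speeds the reaction / the catalyst wakes slowly / the catalyst rests as a dimer / the substrate pairs with itself)

Target climbs slowly at first, an induction period. If this climb follows the clock, runs compared at one time have equally awake catalyst, and the wake cancels from their ratio. At 5.8 h, birch against alder gives a clock order in starting material of 0.587, and larch against birch gives a clock order in partner of 0.932.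

The orders asked are taken at equal target, not equal time, and there the wake does not cancel. Suppose target grows as the clock to a power n. A faster charge then reaches the mark earlier, when less catalyst is awake, and it keeps a share 1/n of its clock order. Call this the surviving share φ, the part of a clock order still seen at equal target. Its upper bound is 1, for a flask with no wake, and its lower bound is 0.5, for a rate rising in step with the clock.

You can tighten the lower bound from the larch run. Between 0.92 h and 3.7 h it gives n = 1.85, so φ = 0.541. The larch reading at 0.92 h is 0.0063 M against a scatter of 0.002 M, so I hold this as an estimated lower edge, not a proven one. The brackets are therefore 0.318 to 0.587 in starting material and 0.504 to 0.932 in partner.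

The forecast gives 0.34 and 0.6, both inside, with 0.6 above my lower edge. It also gives alike for maple against birch, 71 % for cedar, and the catalyst wakes slowly, on the ground that “The lag therefore follows the clock, not the product”.

The flask gives 0.32 and 0.62, alike at a rate ratio of 0.98, 73.3 % for cedar, and the catalyst wakes slowly.

    active catalyst + starting material ⇌ catalyst-substrate complex, settled at all times (1.640 M⁻¹)
    catalyst-substrate complex + partner → target + active catalyst + by-product (2.358 M⁻¹ h⁻¹)
    catalyst → active catalyst (0.3355 h⁻¹)

The low orders come from the wake. In the birch run with all catalyst active from the start, the partner order is 1.0 instead of 0.62. The surviving share is therefore 0.608, above the lower edge of 0.541. With all catalyst active from the start, the apparent catalyst order early in the birch run is 0.98 instead of 0.60, a surviving share of 0.612.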